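## Structural features

The target is a monocyclic elemane with one cyclohexane ring (C5–C10) and no second ring. Going round the ring: the quaternary C10 (methyl C14, vinyl C1=C2), the methylene C9, the acyloxy carbon C8, C7 with the acrylic acid C11(=C13)–C12, the carbinol C6, and C5 with the 3-hydroxyprop-1-en-2-yl unit C4(=C3)–C15. C5, C6, C7 and C8 are four contiguous stereocentres and C5 also adjoins the quaternary stereocentre C10; the configuration is 5S,6R,7S,8S,10R. With α as the ring face holding C4, O6, O8 and the C10 methyl, and β as the face of the vinyl group and C11, the C7 substituent is trans to both neighbouring oxygens. Fragile elements are the (Z)-4-acetoxy-2-methylbut-2-enoate (Z to E isomerisation, acyl migration, allylic acetate), the γ-hydroxy α-methylene acid (closure onto O6 under acid), three terminal alkenes and a primary allylic alcohol; C5–H becomes epimerisable whenever C4 is a carbonyl in an open ring. The real difficulty is the all-carbon quaternary centre C10 next to C5, together with the differentiation of two secondary oxygens (O8 acylated, O6 free) and of two 2-substituted allyl units at different oxidation levels (C15 alcohol, C12 acid). The key step uses the cis-1,4 relation of the C5–C4 and C8–O8 bonds: C4 and O8 are the carbonyl carbon and ring oxygen of a 2-pyrone, C5–C8 are its diene carbons, C7 carries bromine, and methacrolein supplies C9, C10, C1 and C14, so one [4+2] cycloaddition builds the carbocycle inside a 2-oxabicyclo[2.2.2]octenone. The temporary lactone bridge then keeps O8 masked while O6 is introduced, leaves one face of C6=C7 open, and holds C5 as a non-enolisable bridgehead.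

## Logic of the disconnections

**30 from 29 from 28.** The O6–Si and O15–benzyl bonds are cut last. The free γ-hydroxy acid and the primary allylic alcohol are the groups most likely to interfere (lactone closure, over-oxidation), so they are exposed only at the end. The gain is that each earlier intermediate has a single reactive heteroatom site. The forward steps must be neither strongly acidic nor basic and must spare both esters of the C8 side chain.

**28 from 27 from 25 from 24.** The C11=C13 bond is cut and C12 is taken back from acid to aldehyde to silyl ether. An α-methylenation of a C12 aldehyde installs the exocyclic methylene without enolising toward C7, and a chlorite oxidation then gives the acid. This reduces the C7 side chain to a 2-oxyethyl group. The forward steps must unveil the primary silyl ether in the presence of the secondary one and must not isomerise the Z-enoate.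

**24 from 17 and 22; 22 from 21 from 18.** The O8–acyl bond is cut. O8 is the only free hydroxyl in 17 because it was the lactone oxygen, so no selective acylation is needed. The Z geometry of 22 is taken from the ring of 18, where the carboxyl and hydroxymethyl carbons are necessarily cis. The acylation must proceed without Z to E isomerisation and without loss of the allylic acetate.

**17 from 16 from 12 and 14; 12 from 11; 14 from 13.** C4=C3 is cut by methylenation, C4–C15 by addition of an alkoxymethyl anion to a Weinreb amide, and the amide goes back to the C4–O8 lactone. This returns C4 to the oxidation level it has in the pyrone and releases O8 in the same operation. The forward steps must stop at single addition and avoid base at the ketone stage, where C5–H is acidic and O6 is a β-leaving group.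

**11 from 10 from 8.** C1=C2 is cut to the C10 aldehyde, which is kept as a dimethyl acetal while boranes are in use. Making the vinyl group after the hydroboration removes the only alkene that would compete with C6=C7. The forward steps must release a neopentyl aldehyde without acid that would strip silyl ethers, and methylenate it next to a strained lactone.

**8 from 6.** The C6–O, C7–H and C12–O bonds are cut, all three coming from hydroboration of a 2-substituted diene. A syn addition of H and B from the open lactone face sets C6 and C7 in one event with the required trans relation of O6 and the C7 chain. A conjugate borylation of a C7 acyl enone was set aside because C7 would be set by enolate protonation next to the new boryl group, and the product would be a β-acyloxy ketone prone to elimination across C7–C8. The forward step needs boron at C6, not C7, attack from the face opposite the C10 substituent, and survival of the lactone.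

**6 from 5 from 4.** The C7–C11 bond is cut to the alkenyl bromide and a vinyl-tin reagent, and the acetal is taken back to the aldehyde. The bromide placed by the pyrone is used directly as the coupling handle. The coupling must run under neutral conditions and below the temperature of CO2 extrusion.

**4 from 2 and 3.** C5–C10 and C8–C9 are cut in a [4+2] sense. This removes the ring, the quaternary centre and three stereocentres at once and leaves two flat, achiral components. The forward step must give the regiochemistry that joins the oxygen-bearing pyrone terminus to the CH2 of the enal, the endo formyl orientation, and one enal face.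

**2 from 1.** The C–Br bond is cut back to the carboxyl group by bromodecarboxylation. The commercial acid already has the pyrone ring with a leaving group at the right carbon. The forward step must avoid over-bromination at C3.

## Other disconnections considered

**Alternative 1:** The cut is C7–C8. An open-chain aldehyde A2 (C8 formyl; C7=C11 trisubstituted alkene; C5 ester, O6 silyl ether and quaternary C10 already in place) would close under (CH3)2AlCl by an intramolecular carbonyl-ene reaction to cyclohexanol A1.
- In favour: the closure belongs to a well-established class (citronellal-type closures through a chair transition state that sets hydroxyl and isopropenyl trans), so on precedent it is better than the chosen key step. It delivers O8 free and O6 silylated, which equals the hydroxyl differentiation of the chosen plan, and C1=C2 and C11=C13 are already present in A1.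
- Against: A2 must carry C10, C5 and C6 with full control before any ring exists, so the hardest part of the molecule is moved into acyclic stereocontrol. The ene step forms one bond and two stereocentres, against two bonds and three stereocentres including C10 for the cycloaddition. The allylic silyloxy group sits on the ene donor, where the Lewis acid may ionise it, and the required chair places the C5 ester axial. C12 would still need an allylic C–H oxidation, and the C4 ester the same three-carbon elaboration as in the chosen route.
- Step economy: expected to be equal at best, because the steps saved after A1 are spent in reaching A2.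

**Alternative 2:** The cut is at the C6–O and C5–Br bonds of a bridged bromolactone A3. It would arise from the prochiral dienoic acid A4 with N-bromosuccinimide and a chiral bifunctional amidine; A4 comes from 3,5-dimethoxybenzoic acid A5 by reductive methylation.
- In favour: A4 is one step from a cheap arene, and catalytic desymmetrising halolactonisation of cyclohexadiene acids is an established reaction class, so precedent is better than for the chosen key step. It sets the quaternary C10 catalytically at the outset, which is equal to the chosen plan on that point.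
- Against: only C10 survives into the target. The C5 bromide and the C6 ketal are transient, so C5, C6, C7 and C8 must all be set later by substrate control on a ring in which C7 lies between two carbonyl equivalents and is epimerisable. The C4 unit must be attached at a neopentyl carbon by enolate chemistry, since substitution of the bromide is not viable. C1 must be taken from carboxyl to vinyl, and both side chains must be built from outside, whereas the chosen plan brings C4 in with the pyrone.
- Step economy: clearly worse after the key step, although the start is shorter.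

**Alternative 3:** The cuts are C5–C10 and C6–C7, with C1–C11 cleaved later. Oxidation of 2-methoxy-3-methylphenol A8 with PhI(OAc)2 in methanol would give the masked o-benzoquinone A7. A7 would add the enantiopure 2-alkoxy-2,3-dihydrofuran A9, its enantiomer chosen for the required face, in an inverse-demand endo [4+2] to give the bicyclo[2.2.2]octenone A6.
- In favour: cycloadditions of such dienones with enol ethers are well precedented and reliable in regio- and endo-selectivity. The step would set four stereocentres (C5, C6, C7, C10) against three for the chosen key step, and it uses auxiliary control that lies within known chemistry. On both counts it is better than the chosen plan. O6 and C4 arrive cis, as required.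
- Against: the methyl-bearing diene terminus must form a quaternary bridgehead in competition with dimerisation of A7. C8 has no oxygen and would have to be hydroxylated on the C8=C9 bridge with regiocontrol and on the more hindered face. Cleavage of the keto-ketal bridge leaves C1 and C11 as two carboxyl-level carbons that must be told apart: C1 reduced to vinyl and C11 extended by two carbons. In the chosen plan both bridge atoms (C4, O8) stay in the target at the right oxidation level.
- Step economy: longer, mainly through the bridge cleavage, its differentiation and the late C8 oxidation.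

Key step: step 2

Assumption 1: the (S)-series oxazaborolidinium is taken to shield the Si face at C-α of bound 3; if its sense is the reverse, the (R)-antipode is used with no other change.

Assumption 2: 3-methylfuran-2(5H)-one, (tributylstannyl)methanol and all reagents named on the Conditions lines are treated as commercial.

## Steps

Step 1
Reactants: 1 coumalic acid (2-oxo-2H-pyran-5-carboxylic acid)
Product: 2 5-bromo-2H-pyran-2-one
Conditions: NBS, LiOAc (0.2 equiv.), MeCN/H2O, rt
Reagents that add atoms: N-bromosuccinimide, O=C1CCC(=O)N1Br
Why: Halodecarboxylation of the vinylogous carboxylate: bromination at the carboxyl-bearing C5 is followed by loss of CO2, a known conversion of this acid; a slight deficit of NBS limits further bromination at C3.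

Step 2
Reactants: 2 5-bromo-2H-pyran-2-one; 3 methacrolein
Product: 4 (1S,4S,8S)-6-bromo-8-methyl-3-oxo-2-oxabicyclo[2.2.2]oct-5-ene-8-carbaldehyde
Conditions: 3 (3 equiv.), (S)-1-(2-methylphenyl)-3,3-diphenyltetrahydro-1H,3H-pyrrolo[1,2-c][1,3,2]oxazaborole·HN(SO2CF3)2 (20 mol %), CH2Cl2, −40 → −20 °C
Reagents that add atoms: none
Why: Proposed new method: the cationic boron Lewis acid binds the formyl oxygen of 3 (s-trans enal, held by a formyl C–H···O contact), lowers its LUMO and lets the weakly nucleophilic diene of 2 add in a concerted, asynchronous Diels–Alder reaction well below the temperature at which bridged pyrone adducts lose CO2. The closest known reaction types are oxazaborolidinium-catalysed enantioselective Diels–Alder reactions of 2-substituted acroleins with simple dienes, and thermal or achiral Lewis-acid cycloadditions of 3- and 5-bromo-2-pyrones with acrylic dienophiles that give isolable bridged lactones; their combination is without precedent. The six-membered carbocycle closes by intermolecular suprafacial [4+2] addition at both diene termini, with C8–C9 (oxygen-bearing pyrone terminus to the enal CH2) as the leading bond and C5–C10 as the second, and the C4(=O)–O8 lactone bridge results from it. C5 and C8 are the bridgeheads and are cis because the diene reacts on one face. C10 is set relative to them by the endo position of the formyl group under the diene, which the methyl group does not oppose because in the exo position it faces the hydrogen-free lactone bridge and not a CH2 bridge. The absolute sense comes from the catalyst, which blocks the Si face at C-α of the bound enal so that C5 bonds to the Re face; with regiochemistry and endo topology fixed this defines all three centres. The step needs regioselectivity (secured by the pyrone polarity, with the bromide keeping the diene ambiphilic and marking C7), endo selectivity (the least secure point) and enal-face selectivity (catalyst).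

Step 3
Reactants: 4 bridged lactone aldehyde
Product: 5 (1S,4S,8S)-6-bromo-8-(dimethoxymethyl)-8-methyl-2-oxabicyclo[2.2.2]oct-5-en-3-one
Conditions: MeOSiMe3, Me3SiOTf (5 mol %), CH2Cl2, −78 → −30 °C
Reagents that add atoms: methoxytrimethylsilane, CO[Si](C)(C)C
Why: Aprotic silyl-triflate-catalysed acetalisation masks the aldehyde against the boranes of step 5; no free methanol or protic acid is present, so the strained lactone is not transesterified, and no stereocentre is touched.

Step 4
Reactants: 5 bromo lactone acetal
Product: 6 (1S,4S,8S)-8-(dimethoxymethyl)-6-ethenyl-8-methyl-2-oxabicyclo[2.2.2]oct-5-en-3-one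
Conditions: tributyl(vinyl)stannane, Pd(PPh3)4 (5 mol %), CuI (10 mol %), CsF, DMF, 45 °C
Reagents that add atoms: tributyl(vinyl)stannane, C=C[Sn](CCCC)(CCCC)CCCC
Why: Stille coupling of the C7 alkenyl bromide (oxidative addition to zerovalent palladium, tin-to-palladium transfer assisted by CuI and fluoride, reductive elimination) forms C7–C11; the neutral medium and 45 °C spare the lactone and stay below CO2 extrusion.

Step 5
Reactants: 6 diene lactone acetal
Product: 8 lactone diol (6α-OH and 7β-CH2CH2OH; 5-hydroxy syn and 6-(2-hydroxyethyl) anti to the lactone bridge of the 2-oxabicyclo[2.2.2]octan-3-one), via bis-organoborane 7 (not isolated)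
Conditions: 9-BBN, THF, 0 °C → rt; BH3·THF, 0 °C; NaBO3·4H2O, THF/H2O, rt
Reagents that add atoms: sodium perborate tetrahydrate, O.O.O.O.[Na+].[O-]OB=O
Why: 9-BBN hydroborates the terminal vinyl of the diene at C12; BH3 then adds to the strained trisubstituted C6=C7 with boron on the less substituted C6 and from the lactone-bridge face, the other face being screened by the endo dimethoxymethyl group on C10. The syn addition puts C6–B and C7–H both on the α face, so oxidation with retention gives 6α-OH with the C7 chain β (hydroboration–oxidation); perborate avoids the strongly basic peroxide that would open the lactone.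

Step 6
Reactants: 8 lactone diol
Product: 10 bis(triethylsilyl) ether aldehyde (8-methyl-3-oxo-5-(triethylsilyloxy)-6-[2-(triethylsilyloxy)ethyl]-2-oxabicyclo[2.2.2]octane-8-carbaldehyde), via collidinium salt 9 (not isolated)
Conditions: Et3SiOTf (5 equiv.), 2,4,6-collidine (8 equiv.), CH2Cl2, 0 °C → rt; then H2O
Reagents that add atoms: triethylsilyl trifluoromethanesulfonate, CC[Si](CC)(CC)OS(=O)(=O)C(F)(F)F; water, O
Why: The silyl triflate silylates both hydroxyls and ionises the dimethyl acetal to an oxocarbenium ion that collidine traps as an N-(α-methoxyalkyl)pyridinium salt, which water converts to the aldehyde (silyl triflate–pyridine acetal cleavage), so no protic acid meets the silyl ethers. C5 is a bridgehead and cannot enolise, so no stereocentre is at risk.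

Step 7
Reactants: 10 bis(triethylsilyl) ether aldehyde
Product: 11 vinyl lactone (8-ethenyl-8-methyl-5-(triethylsilyloxy)-6-[2-(triethylsilyloxy)ethyl]-2-oxabicyclo[2.2.2]octan-3-one)
Conditions: Ph3PCH3Br, KOtBu, THF, 0 °C; then 10, −78 → 0 °C
Reagents that add atoms: methyltriphenylphosphonium bromide, C[P+](c1ccccc1)(c1ccccc1)c1ccccc1.[Br-]
Why: Wittig methylenation forms C1=C2; the aldehyde is far more electrophilic than the lactone at low temperature and, being α-quaternary, cannot enolise.

Step 8
Reactants: 11 vinyl lactone
Product: 12 hydroxy Weinreb amide (2-ethenyl-4-hydroxy-N-methoxy-N,2-dimethyl-6-(triethylsilyloxy)-5-[2-(triethylsilyloxy)ethyl]cyclohexane-1-carboxamide; 8α-OH free)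
Conditions: MeNH(OMe)·HCl, i-PrMgCl, THF, −20 → 0 °C
Reagents that add atoms: N,O-dimethylhydroxylamine hydrochloride, CNOC.Cl
Why: Aminolysis of the bridged lactone by the chloromagnesium amide (Weinreb amide formation) is driven by release of the boat strain and frees O8 as the only hydroxyl of the molecule; the stereocentres are not involved.

Step 9
Reactants: 13 (tributylstannyl)methanol
Product: 14 tributyl{[(4-methoxyphenyl)methoxy]methyl}stannane
Conditions: NaH, 4-methoxybenzyl chloride, Bu4NI (cat.), THF/DMF, 0 °C → rt
Reagents that add atoms: 4-methoxybenzyl chloride, COc1ccc(CCl)cc1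
Why: Williamson etherification of the primary alkoxide gives the stannane precursor of an alkoxymethyl anion whose protecting group can later be removed oxidatively under neutral conditions.

Step 10
Reactants: 12 hydroxy Weinreb amide; 14 tributyl{[(4-methoxyphenyl)methoxy]methyl}stannane
Product: 16 α-alkoxy ketone (1-{2-ethenyl-4-hydroxy-2-methyl-6-(triethylsilyloxy)-5-[2-(triethylsilyloxy)ethyl]cyclohexyl}-2-[(4-methoxyphenyl)methoxy]ethan-1-one), via alkoxymethyllithium 15 (not isolated)
Conditions: 14 (4 equiv.), n-BuLi (3.8 equiv.), THF, −78 °C; then 12, −78 → −50 °C; aq. NH4Cl at −78 °C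
Reagents that add atoms: none
Why: Tin–lithium exchange gives the α-alkoxymethyllithium; one equivalent deprotonates O8–H and a second adds once to the Weinreb amide, whose chelated tetrahedral adduct survives until the cold quench, forming C4–C15. The ketone is therefore never exposed to base, which protects C5–H and the β-silyloxy group at C6.

Step 11
Reactants: 16 α-alkoxy ketone
Product: 17 allylic ether alcohol (3-ethenyl-4-{3-[(4-methoxyphenyl)methoxy]prop-1-en-2-yl}-3-methyl-5-(triethylsilyloxy)-6-[2-(triethylsilyloxy)ethyl]cyclohexan-1-ol)
Conditions: Cp2Ti(μ-Cl)(μ-CH2)AlMe2 (3 equiv.), pyridine, THF, −40 → 0 °C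
Reagents that add atoms: Tebbe reagent written as Cp2Ti=CH2·ClAlMe2, C[Al](C)Cl.C=[Ti](C1C=CC=C1)C1C=CC=C1
Why: Tebbe methylenation (titanium methylidene, [2+2] addition and cycloreversion) forms C4=C3 without base, so the C5 configuration and the β-silyloxy group are kept; the free O8–H is carried as its titanium alkoxide by the excess reagent.

Step 12
Reactants: 18 3-methylfuran-2(5H)-one
Product: 21 (4-methoxyphenyl)methyl (2Z)-4-acetoxy-2-methylbut-2-enoate, via potassium hydroxy-enoate 19 (not isolated), via PMB hydroxy-enoate 20 (not isolated)
Conditions: KOH (1.0 equiv.), MeOH/H2O, rt, evaporate; 4-methoxybenzyl chloride, DMF, rt; Ac2O, pyridine, DMAP (cat.), 0 °C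
Reagents that add atoms: potassium hydroxide, [K+].[OH-]; 4-methoxybenzyl chloride, COc1ccc(CCl)cc1; acetic anhydride, CC(=O)OC(C)=O
Why: Saponification opens the butenolide with the carboxyl and hydroxymethyl carbons necessarily cis, which fixes the Z geometry. Alkylation of the carboxylate by the benzylic chloride does not activate the carboxyl, so the ring cannot re-close, and immediate acetylation caps the primary hydroxyl.

Step 13
Reactants: 21 (4-methoxyphenyl)methyl (2Z)-4-acetoxy-2-methylbut-2-enoate
Product: 22 (2Z)-4-acetoxy-2-methylbut-2-enoic acid
Conditions: CF3CO2H, anisole, CH2Cl2, 0 °C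
Reagents that add atoms: none
Why: Acidolysis of the 4-methoxybenzyl ester, with the benzylic cation trapped by anisole, frees the acid at 0 °C without touching the acetate or the Z-alkene; the acid is used at once.

Step 14
Reactants: 17 allylic ether alcohol; 22 (2Z)-4-acetoxy-2-methylbut-2-enoic acid
Product: 24 C8 ester (8-O-[(2Z)-4-acetoxy-2-methylbut-2-enoyl] derivative of 17), via mixed anhydride 23 (not isolated)
Conditions: 22, 2,4,6-Cl3C6H2COCl, Et3N, toluene, rt; then 17, toluene, 75 °C
Reagents that add atoms: none
Why: Yamaguchi esterification through the mixed anhydride: the alcohol attacks the unhindered enoyl carbonyl, and omitting a nucleophilic catalyst avoids the addition–elimination path that turns Z-2-methylbut-2-enoates into their E isomers. O8–H is the only free hydroxyl, so no selectivity between oxygens is required.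

Step 15
Reactants: 24 C8 ester
Product: 25 C12 aldehyde (7β-CH2CHO; 6α-OSiEt3 retained)
Conditions: (COCl)2, DMSO, CH2Cl2, −78 → −30 °C; Et3N, −78 °C → rt
Reagents that add atoms: none
Why: Under Swern conditions the chlorodimethylsulfonium ion cleaves the unhindered primary triethylsilyl ether and oxidises the resulting alkoxysulfonium salt to the aldehyde in one operation, while the hindered secondary silyl ether at O6 stays in place.

Step 16
Reactants: 25 C12 aldehyde
Product: 27 α-methylene aldehyde (7β-(3-oxoprop-1-en-2-yl)), via Mannich base 26 (not isolated)
Conditions: CH2=NMe2+ I− (Eschenmoser's salt), Et3N, CH2Cl2, rt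
Reagents that add atoms: N,N-dimethylmethyleneiminium iodide, C=[N+](C)C.[I-]
Why: Mannich reaction of the aldehyde enol with the iminium ion followed by β-elimination of dimethylamine (α-methylenation) forms C11=C13. The only enolisable position is C11, so C7 is not affected.

Step 17
Reactants: 27 α-methylene aldehyde
Product: 28 protected acid (6-O-triethylsilyl and 15-O-(4-methoxybenzyl) derivative of the target)
Conditions: NaClO2, NaH2PO4, 2-methyl-2-butene, t-BuOH/H2O, 0 °C → rt
Reagents that add atoms: sodium chlorite, [Na+].[O-]Cl=O
Why: Pinnick oxidation converts the enal into the acrylic acid at buffered pH, with the alkene scavenger removing hypochlorite before it can attack the four C=C bonds or the anisyl ring.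

Step 18
Reactants: 28 protected acid
Product: 29 6-O-triethylsilyl derivative of the target
Conditions: DDQ, CH2Cl2/pH 7 phosphate buffer, 0 °C → rt
Reagents that add atoms: none
Why: Oxidative cleavage of the 4-methoxybenzyl ether by hydride abstraction and hydrolysis of the oxocarbenium ion frees the C15 alcohol under neutral conditions; O6 is still silylated, so it cannot trap the intermediate cation.

Step 19
Reactants: 29 6-O-triethylsilyl derivative of the target
Product: 30 (5S,6R,7S,8S,10R)-8-[(2Z)-4-acetoxy-2-methylbut-2-enoyloxy]-6,15-dihydroxyelema-1,3,11(13)-trien-12-oic acid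
Conditions: HF·pyridine, pyridine, THF, 0 °C
Reagents that add atoms: none
Why: Fluoride-driven cleavage of the secondary triethylsilyl ether in a pyridine-buffered medium is mild enough to leave the acetate, the Z-enoate and the γ-hydroxy acid in place.

## Compound list

1 | coumalic acid (2-oxo-2H-pyran-5-carboxylic acid) | O=C1C=CC(=CO1)C(=O)O | starting material
2 | 5-bromo-2H-pyran-2-one | O=C1C=CC(Br)=CO1 | intermediate
3 | methacrolein (2-methylprop-2-enal) | CC(=C)C=O | starting material
4 | (1S,4S,8S)-6-bromo-8-methyl-3-oxo-2-oxabicyclo[2.2.2]oct-5-ene-8-carbaldehyde (formyl syn to the C=C bridge; target C10 formyl β, C7 bromide) | O=C[C@@]1(C)C[C@H](O2)C(Br)=C[C@@H]1C2=O | intermediate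
5 | (1S,4S,8S)-6-bromo-8-(dimethoxymethyl)-8-methyl-2-oxabicyclo[2.2.2]oct-5-en-3-one | COC(OC)[C@@]1(C)C[C@H](O2)C(Br)=C[C@@H]1C2=O | intermediate
6 | (1S,4S,8S)-8-(dimethoxymethyl)-6-ethenyl-8-methyl-2-oxabicyclo[2.2.2]oct-5-en-3-one | COC(OC)[C@@]1(C)C[C@H](O2)C(C=C)=C[C@@H]1C2=O | intermediate
7 | bis-organoborane from 6: C6 boryl on the lactone face (drawn as BH2), C12 9-borabicyclo[3.3.1]nonan-9-yl | COC(OC)[C@@]1(C)C[C@H]2[C@@H](CCB3C4CCCC3CCC4)[C@H]([BH2])[C@@H]1C(=O)O2 | intermediate
8 | 8-(dimethoxymethyl)-5-hydroxy-6-(2-hydroxyethyl)-8-methyl-2-oxabicyclo[2.2.2]octan-3-one, 5-OH syn and 6-chain anti to the lactone bridge (6α-OH, 7β-CH2CH2OH) | COC(OC)[C@@]1(C)C[C@H]2[C@@H](CCO)[C@H](O)[C@@H]1C(=O)O2 | intermediate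
9 | N-(α-methoxyalkyl)-2,4,6-trimethylpyridinium triflate of the bis(triethylsilyl) ether of 8 (either configuration at the new N,O-acetal carbon) | COC([n+]1c(C)cc(C)cc1C)[C@@]2(C)C[C@H]3[C@@H](CCO[Si](CC)(CC)CC)[C@H](O[Si](CC)(CC)CC)[C@@H]2C(=O)O3.[O-]S(=O)(=O)C(F)(F)F | intermediate
10 | 8-methyl-3-oxo-5-(triethylsilyloxy)-6-[2-(triethylsilyloxy)ethyl]-2-oxabicyclo[2.2.2]octane-8-carbaldehyde (configuration as in 8) | O=C[C@@]1(C)C[C@H]2[C@@H](CCO[Si](CC)(CC)CC)[C@H](O[Si](CC)(CC)CC)[C@@H]1C(=O)O2 | intermediate
11 | 8-ethenyl-8-methyl-5-(triethylsilyloxy)-6-[2-(triethylsilyloxy)ethyl]-2-oxabicyclo[2.2.2]octan-3-one | C=C[C@@]1(C)C[C@H]2[C@@H](CCO[Si](CC)(CC)CC)[C@H](O[Si](CC)(CC)CC)[C@@H]1C(=O)O2 | intermediate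
12 | 2-ethenyl-4-hydroxy-N-methoxy-N,2-dimethyl-6-(triethylsilyloxy)-5-[2-(triethylsilyloxy)ethyl]cyclohexane-1-carboxamide (5α-amide, 6α-OSiEt3, 7β-chain, 8α-OH, 10α-methyl, 10β-vinyl) | C=C[C@@]1(C)C[C@H](O)[C@@H](CCO[Si](CC)(CC)CC)[C@H](O[Si](CC)(CC)CC)[C@@H]1C(=O)N(C)OC | intermediate
13 | (tributylstannyl)methanol | CCCC[Sn](CCCC)(CCCC)CO | starting material
14 | tributyl{[(4-methoxyphenyl)methoxy]methyl}stannane | CCCC[Sn](CCCC)(CCCC)COCc1ccc(OC)cc1 | intermediate
15 | {[(4-methoxyphenyl)methoxy]methyl}lithium | [Li]COCc1ccc(OC)cc1 | intermediate
16 | 1-{2-ethenyl-4-hydroxy-2-methyl-6-(triethylsilyloxy)-5-[2-(triethylsilyloxy)ethyl]cyclohexyl}-2-[(4-methoxyphenyl)methoxy]ethan-1-one (configuration as in 12) | C=C[C@@]1(C)C[C@H](O)[C@@H](CCO[Si](CC)(CC)CC)[C@H](O[Si](CC)(CC)CC)[C@@H]1C(=O)COCc1ccc(OC)cc1 | intermediate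
17 | 3-ethenyl-4-{3-[(4-methoxyphenyl)methoxy]prop-1-en-2-yl}-3-methyl-5-(triethylsilyloxy)-6-[2-(triethylsilyloxy)ethyl]cyclohexan-1-ol (configuration as in 12) | C=C[C@@]1(C)C[C@H](O)[C@@H](CCO[Si](CC)(CC)CC)[C@H](O[Si](CC)(CC)CC)[C@@H]1C(=C)COCc1ccc(OC)cc1 | intermediate
18 | 3-methylfuran-2(5H)-one | CC1=CCOC1=O | starting material
19 | potassium (2Z)-4-hydroxy-2-methylbut-2-enoate | [K+].[O-]C(=O)/C(C)=C\CO | intermediate
20 | (4-methoxyphenyl)methyl (2Z)-4-hydroxy-2-methylbut-2-enoate | COc1ccc(COC(=O)/C(C)=C\CO)cc1 | intermediate
21 | (4-methoxyphenyl)methyl (2Z)-4-acetoxy-2-methylbut-2-enoate | COc1ccc(COC(=O)/C(C)=C\COC(C)=O)cc1 | intermediate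
22 | (2Z)-4-acetoxy-2-methylbut-2-enoic acid | OC(=O)/C(C)=C\COC(C)=O | intermediate
23 | (2Z)-4-acetoxy-2-methylbut-2-enoic 2,4,6-trichlorobenzoic anhydride | O=C(OC(=O)/C(C)=C\COC(C)=O)c1c(Cl)cc(Cl)cc1Cl | intermediate
24 | 8-O-[(2Z)-4-acetoxy-2-methylbut-2-enoyl] ester of 17 | C=C[C@@]1(C)C[C@H](OC(=O)/C(C)=C\COC(C)=O)[C@@H](CCO[Si](CC)(CC)CC)[C@H](O[Si](CC)(CC)CC)[C@@H]1C(=C)COCc1ccc(OC)cc1 | intermediate
25 | C12 aldehyde: 24 with the 7β-CH2CH2OSiEt3 group replaced by 7β-CH2CHO | C=C[C@@]1(C)C[C@H](OC(=O)/C(C)=C\COC(C)=O)[C@@H](CC=O)[C@H](O[Si](CC)(CC)CC)[C@@H]1C(=C)COCc1ccc(OC)cc1 | intermediate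
26 | Mannich base: 25 with a (dimethylamino)methyl group on C11 (either configuration at C11) | C=C[C@@]1(C)C[C@H](OC(=O)/C(C)=C\COC(C)=O)[C@@H](C(CN(C)C)C=O)[C@H](O[Si](CC)(CC)CC)[C@@H]1C(=C)COCc1ccc(OC)cc1 | intermediate
27 | α-methylene aldehyde: 7β-(3-oxoprop-1-en-2-yl), 6α-OSiEt3, 15-O-(4-methoxybenzyl) | C=C[C@@]1(C)C[C@H](OC(=O)/C(C)=C\COC(C)=O)[C@@H](C(=C)C=O)[C@H](O[Si](CC)(CC)CC)[C@@H]1C(=C)COCc1ccc(OC)cc1 | intermediate
28 | 6-O-triethylsilyl-15-O-(4-methoxybenzyl) derivative of the target acid | C=C[C@@]1(C)C[C@H](OC(=O)/C(C)=C\COC(C)=O)[C@@H](C(=C)C(=O)O)[C@H](O[Si](CC)(CC)CC)[C@@H]1C(=C)COCc1ccc(OC)cc1 | intermediate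
29 | 6-O-triethylsilyl derivative of the target acid | C=C[C@@]1(C)C[C@H](OC(=O)/C(C)=C\COC(C)=O)[C@@H](C(=C)C(=O)O)[C@H](O[Si](CC)(CC)CC)[C@@H]1C(=C)CO | intermediate
30 | (5S,6R,7S,8S,10R)-8-[(2Z)-4-acetoxy-2-methylbut-2-enoyloxy]-6,15-dihydroxyelema-1,3,11(13)-trien-12-oic acid (CNP0261293.4) | C=C[C@@]1(C)C[C@H](OC(=O)/C(C)=C\COC(C)=O)[C@@H](C(=C)C(=O)O)[C@H](O)[C@@H]1C(=C)CO | target

## Step count and least certain steps

Total: 19 steps (16 in the main line, 1 for stannane 14, 2 for acid 22). Longest linear sequence: 16 steps (steps 1–8, 10, 11 and 14–19, from 1 to 30).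

**Step 2 (key step, the one step beyond precedent).** The endo preference may be insufficient, because methyl and formyl compete for the position under the diene. Turnover may be slow, because the pyrone and product lactone carbonyls compete with the enal for the boron Lewis acid. Facial selectivity may erode if this poor diene forces a higher temperature. The fallback uses known chemistry and sets out from 2 and 3: uncatalysed thermal cycloaddition (toluene, 100 °C, sealed tube), of the kind established for bromopyrones with acrylic dienophiles, should give the racemic endo aldehyde, that is 4 together with its enantiomer (1R,4R,8R)-6-bromo-8-methyl-3-oxo-2-oxabicyclo[2.2.2]oct-5-ene-8-carbaldehyde F1. After chromatographic removal of any exo isomer the racemate is resolved by preparative chromatography on a chiral stationary phase, and the route is rejoined at 4.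

**Step 5.** Regiocontrol may be lost at the diene terminus, the borane may reduce the strained lactone before the hindered ring alkene has reacted, or the oxidative work-up may open the lactone. The fallback takes the two hydroborations apart so that the ring alkene meets a single equivalent of borane on a substrate with no other alkene and no free hydroxyl. It sets out from 6: 9-BBN followed by perborate gives the homoallylic alcohol F2, and Et3SiCl with imidazole gives its triethylsilyl ether F3. BH3·SMe2 (1.1 equiv., 0 °C) and perborate then give the 6α-alcohol F4. The conditions of step 6 silylate O6, cleave the acetal and bring the sequence back at 10.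

**Step 14.** The Z-enoate may isomerise to E, or the allylic acetate may be lost, during a slow acylation of the flanked secondary alcohol; the free acid 22 may also revert to the butenolide on standing. The fallback builds the side chain on the substrate and sets out from 17: carbodiimide esterification with 2-[bis(2,2,2-trifluoroethoxy)phosphoryl]propanoic acid gives the phosphonate ester F5. A Still–Gennari olefination (KN(SiMe3)2, 18-crown-6, THF, −78 °C) with 2-oxoethyl acetate then forms the Z-trisubstituted enoate directly and returns to 24.

**Step 19.** The acidic fluoride source may close the γ-hydroxy acid onto O6 or move an acyl group while the hindered silyl ether is slowly cleaved. The fallback reorders the end game so that the acid is formed only after the silyl group is gone. It sets out from 27: HF·pyridine/pyridine gives the hydroxy enal F6 (possibly in equilibrium with its lactol). Chlorite oxidation under the buffered conditions of step 17 gives the hydroxy acid 4-methoxybenzyl ether F7, and DDQ as in step 18 delivers 30.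

## Further compounds

F1 | step 2 | (1R,4R,8R)-6-bromo-8-methyl-3-oxo-2-oxabicyclo[2.2.2]oct-5-ene-8-carbaldehyde (enantiomer of 4) | O=C[C@]1(C)C[C@@H](O2)C(Br)=C[C@H]1C2=O
F2 | step 5 | (1S,4S,8S)-8-(dimethoxymethyl)-6-(2-hydroxyethyl)-8-methyl-2-oxabicyclo[2.2.2]oct-5-en-3-one | COC(OC)[C@@]1(C)C[C@H](O2)C(CCO)=C[C@@H]1C2=O
F3 | step 5 | 8-(dimethoxymethyl)-8-methyl-6-[2-(triethylsilyloxy)ethyl]-2-oxabicyclo[2.2.2]oct-5-en-3-one | COC(OC)[C@@]1(C)C[C@H](O2)C(CCO[Si](CC)(CC)CC)=C[C@@H]1C2=O
F4 | step 5 | 8-(dimethoxymethyl)-5-hydroxy-8-methyl-6-[2-(triethylsilyloxy)ethyl]-2-oxabicyclo[2.2.2]octan-3-one (6α-OH, 7β-chain) | COC(OC)[C@@]1(C)C[C@H]2[C@@H](CCO[Si](CC)(CC)CC)[C@H](O)[C@@H]1C(=O)O2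
F5 | step 14 | 8-O-{2-[bis(2,2,2-trifluoroethoxy)phosphoryl]propanoyl} ester of 17 | C=C[C@@]1(C)C[C@H](OC(=O)C(C)P(=O)(OCC(F)(F)F)OCC(F)(F)F)[C@@H](CCO[Si](CC)(CC)CC)[C@H](O[Si](CC)(CC)CC)[C@@H]1C(=C)COCc1ccc(OC)cc1
F6 | step 19 | hydroxy enal: 27 without the triethylsilyl group | C=C[C@@]1(C)C[C@H](OC(=O)/C(C)=C\COC(C)=O)[C@@H](C(=C)C=O)[C@H](O)[C@@H]1C(=C)COCc1ccc(OC)cc1
F7 | step 19 | 15-O-(4-methoxybenzyl) ether of the target acid | C=C[C@@]1(C)C[C@H](OC(=O)/C(C)=C\COC(C)=O)[C@@H](C(=C)C(=O)O)[C@H](O)[C@@H]1C(=C)COCc1ccc(OC)cc1
A1 | alternative 1 | methyl 6-(tert-butyldimethylsilyloxy)-2-ethenyl-4-hydroxy-2-methyl-5-(prop-1-en-2-yl)cyclohexane-1-carboxylate (ene product) | C=C[C@@]1(C)C[C@H](O)[C@@H](C(C)=C)[C@H](O[Si](C)(C)C(C)(C)C)[C@@H]1C(=O)OC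
A2 | alternative 1 | methyl 3-(tert-butyldimethylsilyloxy)-5-methyl-2-(3-methyl-5-oxopent-1-en-3-yl)hex-4-enoate (open-chain aldehyde) | C=C[C@@](C)(CC=O)[C@@H](C(=O)OC)[C@@H](O[Si](C)(C)C(C)(C)C)C=C(C)C
A3 | alternative 2 | 8-bromo-3,5-dimethoxy-1-methyl-6-oxabicyclo[3.2.1]oct-2-en-7-one (bromolactone) | O=C1O[C@]2(OC)CC(OC)=C[C@@]1(C)[C@H]2Br
A4 | alternative 2 | 3,5-dimethoxy-1-methylcyclohexa-2,5-diene-1-carboxylic acid | COC1=CC(C)(C(=O)O)C=C(OC)C1
A5 | alternative 2 | 3,5-dimethoxybenzoic acid | COc1cc(OC)cc(c1)C(=O)O
A6 | alternative 3 | endo cycloadduct: bicyclo[2.2.2]octenone keto-ketal with fused tetrahydrofuran (1-phenylethyl) acetal | COC3(OC)[C@@]1(C)C=C[C@@H](C3=O)[C@H](O4)[C@@H]1CC4OC(C)c2ccccc2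
A7 | alternative 3 | 6,6-dimethoxy-5-methylcyclohexa-2,4-dien-1-one | COC1(OC)C(C)=CC=CC1=O
A8 | alternative 3 | 2-methoxy-3-methylphenol | COc1c(C)cccc1O
A9 | alternative 3 | 2-(1-phenylethoxy)-2,3-dihydrofuran (single enantiomer of the like diastereomer; the SMILES here and for A6 omit the configuration of its two stereocentres) | O1C=CCC1OC(C)c1ccccc1
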